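If I put the same charge into baths at different temperatures, which flask holds the most target at the end?

common to all: substrate 0.50 M; reagent 0.475 M; time 15 h
- Thursday's: temperature −25 °C
- Saturday's: temperature 25 °C
- Sunday's: temperature 0 °C

    substrate + reagent ⇌ target + released group (K1 = 4.5, k1 = 0.0045 L mol⁻¹ min⁻¹, Ea1 = 75.0 kJ mol⁻¹, ΔH1 = −29.0 kJ mol⁻¹)
    crystals ⇌ released group, rate k2*(cs2 - [released group]) while solid is left; crystals form when [released group] > cs2 (cs2 = 0.074 M, k2 = 0.068 min⁻¹)
    target ⇌ isomer of the product (K3 = 1.4, k3 = 0.0015 min⁻¹, Ea3 = 93.0 kJ mol⁻¹, ΔH3 = −38.0 kJ mol⁻¹)
    (constants at 25 °C)

- for released group the crystals are counted in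
- as a solid, counted per litre of solution: crystals
- constants are those at 25 °C; use the activation energies and enthalpies for any other temperature

- the flask with the highest amount of target, in percent of the substrate charged ("all alike" if they lie within 1.5 percentage points) (Thursday's / Saturday's / Sunday's / all alike)
- final target, as a percentage of the substrate charged, in Thursday's
- final target, as a percentage of the substrate charged, in Saturday's
- final target, as a percentage of the substrate charged, in Sunday's

Two numbers seem to clash. The first step's equilibrium constant is 47.5 in Thursday's flask and 4.50 in Saturday's, about ten times better in the cold, yet its forward constant is 440 times slower there. The constant says where a flask stops, not how far it gets in the time allowed, so I reckon with the fraction of substrate left. For near-equal charges and no back step, that fraction is one over one plus the clock. Thursday's gives 0.00433 for this clock: forward constant of the first step at the flask's temperature, times reagent charge, times time.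

That clock is far below one, so Thursday's keeps 99.6% of its substrate and makes 0.431% target. This is kinetic, not thermodynamic, control. The isomer step's relaxation half-life there, 596 d, is long against 15 h, so the target stays target.

Saturday's clock is 1.92, which leaves 34.2% of the substrate and makes 65.8% target plus isomer. The reagent shortfall and the back step both leave somewhat more. The isomer step has time here, with rate constant times time at 1.35. The target's equilibrium share of the pair is 41.7%, so I expect Saturday's target between 27.4% and 65.8%.

Sunday's bath stands midway, so I take the square root of the factor as a rough guide. That gives a clock of 0.0913 and about 8.37% target, a rough figure. Saturday's leads.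

The forecast names Saturday's, with 0.43% (0.38% to 0.48%) for Thursday's, 35% (32% to 38%) for Saturday's and 10.4% (9.5% to 11.2%) for Sunday's, holding that “the Arrhenius slowdown leaves little conversion in 15 h”. The simulation gives Saturday's, with target at 0.431% in Thursday's, 36.0% in Saturday's and 10.5% in Sunday's, the last above my rough 8.37%.

In Thursday's flask the first step's relaxation half-life at 15.0 h is 48.9 d, long against the 15 h allowed, and shorter than the isomer step's 596 d. After 150 h that flask's target stands at 4.13%. Thursday's flask with 0.28 M of reagent has its clock scaled with the charge to 0.00255, which promises 0.255% target; the computed result is 0.254%.

The numbers of this flask are invented; the rest is arithmetic.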